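**Retrosynthetic overview**
1. Target ⇒ its bis-silyl ether; the (Z)-arylidene is cut by aldol condensation into a (3S)-3-aryl-3-prenylfuran-2,4-dione and a protected 4-hydroxy-3-prenylbenzaldehyde.
2. Furandione ⇒ 4-hydroxy-γ-lactone (oxidation) ⇒ β-lactone (O-to-O acyl shift) ⇒ aryl(prenyl)ketene + silyloxyacetaldehyde by a chiral-carbene-catalysed [2+2] that sets the quaternary carbon.
3. Ketene ⇒ α-prenylated arylacetic acid; both ortho-prenyl phenols ⇒ bromophenols + prenyl boronate (Suzuki–Miyaura).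
4. Ring order: both benzene rings are bought; the four-membered lactone and then the five-membered lactone are formed in one flask; no other ring is made.

Abbreviations: TBS = tert-butyldimethylsilyl; prenyl = 3-methylbut-2-en-1-yl; IPent = 1,3-bis[2,6-di(pentan-3-yl)phenyl]imidazol-2-ylidene; CSA = camphor-10-sulfonic acid; DBU = 1,8-diazabicyclo[5.4.0]undec-7-ene.

Assumption: the (5S)-configured triazolium salt is taken to give the 3S β-lactone; if the sense of induction is the opposite, its (5R) antipode (from D-pyroglutamic acid) is used under the same conditions.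

**Route**

Step 1
Reactants: 1 2-(3-bromo-4-hydroxyphenyl)acetic acid
Product: 2 2-(4-hydroxy-3-prenylphenyl)acetic acid
Conditions: prenyl boronic acid pinacol ester (1.5 equiv), PdCl2(IPent)(3-chloropyridine) (2 mol%), 5 M aq. KOH, THF, 70 °C; then dilute HCl
Reagents that add atoms: 4,4,5,5-tetramethyl-2-(3-methylbut-2-en-1-yl)-1,3,2-dioxaborolane, CC(C)=CCB1OC(C)(C)C(C)(C)O1
Why: Suzuki–Miyaura allyl–aryl coupling in which the bulky carbene–palladium catalyst transfers the prenyl group through its unsubstituted carbon, giving the linear ortho-prenyl phenol while carboxylate and phenoxide stay inert.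

Step 2
Reactants: 2 2-(4-hydroxy-3-prenylphenyl)acetic acid
Product: 4 2-[4-(TBS-oxy)-3-prenylphenyl]acetic acid, via bis-silyl ester 3 (not isolated)
Conditions: TBSCl (2.3 equiv), imidazole, DMF, rt; then AcOH/THF/H2O, rt
Reagents that add atoms: tert-butyldimethylsilyl chloride, CC(C)(C)[Si](C)(C)Cl
Why: Silylation of both acidic OH groups followed by selective hydrolysis of the labile silyl ester, which the aryl silyl ether survives, leaves only the phenol protected.

Step 3
Reactants: 4 2-[4-(TBS-oxy)-3-prenylphenyl]acetic acid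
Product: 5 (±)-2-[4-(TBS-oxy)-3-prenylphenyl]-5-methylhex-4-enoic acid
Conditions: LiN(i-Pr)2 (2.2 equiv), THF, −78 → 0 °C; prenyl bromide, −78 °C → rt; cold 1 M HCl
Reagents that add atoms: 1-bromo-3-methylbut-2-ene, CC(C)=CCBr
Why: Carboxylic acid dianion (enediolate) alkylation places the prenyl group on the benzylic carbon by SN2 attack on the allylic bromide; the new centre is racemic and is erased at the ketene stage.

Step 4
Reactants: 5 (±)-2-[4-(TBS-oxy)-3-prenylphenyl]-5-methylhex-4-enoic acid; 6 2-(TBS-oxy)acetaldehyde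
Product: 10 (3S,4RS)-3-[4-(TBS-oxy)-3-prenylphenyl]-4-hydroxy-3-prenyloxolan-2-one, via acid chloride 7 (not isolated), via ketene 8 (not isolated), via β-lactone 9 (not isolated)
Conditions: 1-chloro-N,N,2-trimethylprop-1-en-1-amine, toluene, 0 °C → rt; Et3N, rt, filtration under Ar; 6 (1.2 equiv), (5S)-5-[diphenyl(trimethylsilyloxy)methyl]-2-phenyl-6,7-dihydro-5H-pyrrolo[2,1-c][1,2,4]triazol-2-ium tetrafluoroborate (10 mol%), Cs2CO3 (10 mol%), toluene, −20 °C → rt; then CSA (30 mol%), MeOH, 0 °C → rt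
Reagents that add atoms: none
Why: Proposed new method: neutral chloride formation and dehydrochlorination give aryl alkyl ketene 8, the chiral carbene adds to it to form an azolium enolate whose less shielded face attacks the α-oxygenated aldehyde 6 and closes to β-lactone 9, fixing the quaternary carbon as S (C4 forms as a mixture and is erased in step 5), and acid-catalysed removal of the primary silyl ether (the aryl silyl ether is stable to CSA/MeOH) lets the freed alcohol open the strained four-membered lactone and close the five-membered one by O-to-O acyl shift, so that both lactone rings are formed in one flask; the closest known reactions are the carbene-catalysed formal [2+2] cycloaddition of aryl alkyl ketenes with 2-oxoaldehydes and electron-poor aldehydes and the translactonisation of 4-(hydroxymethyl)-β-lactones to γ-lactones.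

Step 5
Reactants: 10 (3S,4RS)-3-[4-(TBS-oxy)-3-prenylphenyl]-4-hydroxy-3-prenyloxolan-2-one
Product: 11 (3S)-3-[4-(TBS-oxy)-3-prenylphenyl]-3-prenylfuran-2,4(3H,5H)-dione
Conditions: Dess–Martin periodinane, CH2Cl2, 0 °C → rt
Reagents that add atoms: none
Why: Dess–Martin oxidation of the hindered secondary alcohol is neutral, removes the C4 stereocentre and leaves the silyl ether, the prenyl alkenes and the non-enolisable S quaternary carbon untouched.

Step 6
Reactants: 12 3-bromo-4-hydroxybenzaldehyde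
Product: 13 4-hydroxy-3-prenylbenzaldehyde
Conditions: prenyl boronic acid pinacol ester (1.5 equiv), PdCl2(IPent)(3-chloropyridine) (2 mol%), 5 M aq. KOH, THF, 70 °C; then dilute HCl
Reagents that add atoms: 4,4,5,5-tetramethyl-2-(3-methylbut-2-en-1-yl)-1,3,2-dioxaborolane, CC(C)=CCB1OC(C)(C)C(C)(C)O1
Why: The same α-selective Suzuki–Miyaura allyl–aryl coupling as in step 1; the para-oxido benzaldehyde is too deactivated for Cannizzaro chemistry under the basic conditions.

Step 7
Reactants: 13 4-hydroxy-3-prenylbenzaldehyde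
Product: 14 4-(TBS-oxy)-3-prenylbenzaldehyde
Conditions: TBSCl, imidazole, CH2Cl2, rt
Reagents that add atoms: tert-butyldimethylsilyl chloride, CC(C)(C)[Si](C)(C)Cl
Why: Standard phenol silylation restores the electrophilicity of the aldehyde and removes the acidic proton before the enolate chemistry of step 8.

Step 8
Reactants: 11 (3S)-3-[4-(TBS-oxy)-3-prenylphenyl]-3-prenylfuran-2,4(3H,5H)-dione; 14 4-(TBS-oxy)-3-prenylbenzaldehyde
Product: 17 (3S,5Z)-3-[4-(TBS-oxy)-3-prenylphenyl]-5-{[4-(TBS-oxy)-3-prenylphenyl]methylidene}-3-prenylfuran-2,4(3H,5H)-dione, via aldol adduct 15 (not isolated), via aldol acetate 16 (not isolated)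
Conditions: LiN(SiMe3)2 (1.05 equiv), THF, −78 °C; 14; Ac2O (1.1 equiv), −78 → 0 °C; DBU, 0 °C → rt
Reagents that add atoms: none
Why: Aldol condensation by directed addition of the C5 lithium enolate (the only enolisable position) to 14, O-acetylation and E1cB elimination gives the arylidene, the Z isomer (aryl syn to the ring oxygen, away from the C4 carbonyl) being thermodynamically preferred as in aurones and pulvinones, and C3 is not touched.

Step 9
Reactants: 17 (3S,5Z)-3-[4-(TBS-oxy)-3-prenylphenyl]-5-{[4-(TBS-oxy)-3-prenylphenyl]methylidene}-3-prenylfuran-2,4(3H,5H)-dione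
Product: 18 (3S,5Z)-3-(4-hydroxy-3-prenylphenyl)-5-[(4-hydroxy-3-prenylphenyl)methylidene]-3-prenylfuran-2,4(3H,5H)-dione (CNP0567773.1)
Conditions: HF·pyridine, pyridine, THF, 0 °C → rt
Reagents that add atoms: none
Why: Fluoride cleavage of the two aryl silyl ethers under pyridine-buffered conditions is mild enough for the acylating furandione, the enol ester and the ortho-prenyl phenols (no chroman formation).

**Compound list**
1 | 2-(3-bromo-4-hydroxyphenyl)acetic acid | OC(=O)Cc1ccc(O)c(Br)c1 | starting material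
2 | 2-(4-hydroxy-3-prenylphenyl)acetic acid | OC(=O)Cc1ccc(O)c(CC=C(C)C)c1 | intermediate
3 | tert-butyldimethylsilyl 2-[4-(TBS-oxy)-3-prenylphenyl]acetate | CC(C)(C)[Si](C)(C)OC(=O)Cc1ccc(O[Si](C)(C)C(C)(C)C)c(CC=C(C)C)c1 | intermediate
4 | 2-[4-(TBS-oxy)-3-prenylphenyl]acetic acid | OC(=O)Cc1ccc(O[Si](C)(C)C(C)(C)C)c(CC=C(C)C)c1 | intermediate
5 | (±)-2-[4-(TBS-oxy)-3-prenylphenyl]-5-methylhex-4-enoic acid | OC(=O)C(CC=C(C)C)c1ccc(O[Si](C)(C)C(C)(C)C)c(CC=C(C)C)c1 | intermediate
6 | 2-(TBS-oxy)acetaldehyde | O=CCO[Si](C)(C)C(C)(C)C | starting material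
7 | (±)-2-[4-(TBS-oxy)-3-prenylphenyl]-5-methylhex-4-enoyl chloride | ClC(=O)C(CC=C(C)C)c1ccc(O[Si](C)(C)C(C)(C)C)c(CC=C(C)C)c1 | intermediate
8 | 2-[4-(TBS-oxy)-3-prenylphenyl]-5-methylhexa-1,4-dien-1-one (aryl prenyl ketene) | O=C=C(CC=C(C)C)c1ccc(O[Si](C)(C)C(C)(C)C)c(CC=C(C)C)c1 | intermediate
9 | (3S,4RS)-3-[4-(TBS-oxy)-3-prenylphenyl]-3-prenyl-4-[(TBS-oxy)methyl]oxetan-2-one | CC(C)(C)[Si](C)(C)OCC1OC(=O)[C@@]1(CC=C(C)C)c2ccc(O[Si](C)(C)C(C)(C)C)c(CC=C(C)C)c2 | intermediate
10 | (3S,4RS)-3-[4-(TBS-oxy)-3-prenylphenyl]-4-hydroxy-3-prenyloxolan-2-one | OC1COC(=O)[C@@]1(CC=C(C)C)c2ccc(O[Si](C)(C)C(C)(C)C)c(CC=C(C)C)c2 | intermediate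
11 | (3S)-3-[4-(TBS-oxy)-3-prenylphenyl]-3-prenylfuran-2,4(3H,5H)-dione | O=C1COC(=O)[C@@]1(CC=C(C)C)c2ccc(O[Si](C)(C)C(C)(C)C)c(CC=C(C)C)c2 | intermediate
12 | 3-bromo-4-hydroxybenzaldehyde | O=Cc1ccc(O)c(Br)c1 | starting material
13 | 4-hydroxy-3-prenylbenzaldehyde | O=Cc1ccc(O)c(CC=C(C)C)c1 | intermediate
14 | 4-(TBS-oxy)-3-prenylbenzaldehyde | O=Cc1ccc(O[Si](C)(C)C(C)(C)C)c(CC=C(C)C)c1 | intermediate
15 | (3S)-3-[4-(TBS-oxy)-3-prenylphenyl]-5-{hydroxy[4-(TBS-oxy)-3-prenylphenyl]methyl}-3-prenylfuran-2,4(3H,5H)-dione (mixture at C5 and the carbinol carbon) | OC(c1ccc(O[Si](C)(C)C(C)(C)C)c(CC=C(C)C)c1)C2OC(=O)[C@@](CC=C(C)C)(c3ccc(O[Si](C)(C)C(C)(C)C)c(CC=C(C)C)c3)C2=O | intermediate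
16 | acetate of 15 at the carbinol oxygen | CC(=O)OC(c1ccc(O[Si](C)(C)C(C)(C)C)c(CC=C(C)C)c1)C2OC(=O)[C@@](CC=C(C)C)(c3ccc(O[Si](C)(C)C(C)(C)C)c(CC=C(C)C)c3)C2=O | intermediate
17 | (3S,5Z)-3-[4-(TBS-oxy)-3-prenylphenyl]-5-{[4-(TBS-oxy)-3-prenylphenyl]methylidene}-3-prenylfuran-2,4(3H,5H)-dione | CC(C)=CCc1cc(/C=C2\OC(=O)[C@@](CC=C(C)C)(c3ccc(O[Si](C)(C)C(C)(C)C)c(CC=C(C)C)c3)C2=O)ccc1O[Si](C)(C)C(C)(C)C | intermediate
18 | (3S,5Z)-3-(4-hydroxy-3-prenylphenyl)-5-[(4-hydroxy-3-prenylphenyl)methylidene]-3-prenylfuran-2,4(3H,5H)-dione | CC(C)=CCc1cc(/C=C2\OC(=O)[C@@](CC=C(C)C)(c3ccc(O)c(CC=C(C)C)c3)C2=O)ccc1O | target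

**Step count and risks**

Total: 9 steps. Longest linear sequence: 7 steps (1, 2, 3, 4, 5, 8, 9).

Steps most likely to fail:

- **Step 4.** The carbene may react poorly with the enolisable, only moderately activated aldehyde 6 (ketene dimerisation, benzoin-type side reactions). The two β-lactone diastereomers might also not share the C3 configuration, which would lower the ee after step 5. The fallback sets out from 4 and returns at 11. Acid 4 is esterified with methyl glycolate (DCC, DMAP) to the glycolate ester methyl 2-({[4-(TBS-oxy)-3-prenylphenyl]acetyl}oxy)acetate F1. Dieckmann cyclisation with LiN(SiMe3)2 gives the tetronic acid 3-[4-(TBS-oxy)-3-prenylphenyl]-4-hydroxyfuran-2(5H)-one F2. Palladium-catalysed asymmetric allylic alkylation of its enolate with tert-butyl prenyl carbonate (Pd2(dba)3, the DACH-phenyl Trost ligand antipode that gives the S product) then C-prenylates at the unsubstituted allyl terminus and creates the quaternary carbon, giving 11 directly; steps 3 to 5 are then not needed.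

- **Step 8.** Retro-aldol reaction, incomplete elimination, an E/Z mixture or opening of the acylating lactone are possible. The fallback replaces the aldol by a Wittig olefination; it sets out from 11 (and uses 14) and returns at 17. The lithium enolate of 11 is brominated with N-bromosuccinimide at −78 °C to (3S)-5-bromo-3-[4-(TBS-oxy)-3-prenylphenyl]-3-prenylfuran-2,4(3H,5H)-dione F3. PPh3 converts this into {(4S)-4-[4-(TBS-oxy)-3-prenylphenyl]-3,5-dioxo-4-prenyloxolan-2-yl}triphenylphosphonium bromide F4. Treatment of F4 with Et3N and 14 in toluene at 60 °C gives 17 through the keto-stabilised ylide.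

- **Step 1.** Attack through the substituted allyl carbon (reverse prenyl), protodeboronation or slow oxidative addition into the bromophenoxide are possible. The fallback reverses the polarity of the partners; it sets out from 1 and returns at 2. Miyaura borylation (B2pin2, PdCl2(dppf), KOAc, dioxane) gives the aryl boronate 2-[4-hydroxy-3-(4,4,5,5-tetramethyl-1,3,2-dioxaborolan-2-yl)phenyl]acetic acid F5. Palladium-catalysed allyl–aryl coupling with prenyl methyl carbonate (Pd(PPh3)4, aq. K2CO3) transfers the aryl group to the unsubstituted terminus of the π-prenyl palladium complex and gives 2.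

**Further compounds**
F1 | step 4 | methyl 2-({[4-(TBS-oxy)-3-prenylphenyl]acetyl}oxy)acetate | COC(=O)COC(=O)Cc1ccc(O[Si](C)(C)C(C)(C)C)c(CC=C(C)C)c1
F2 | step 4 | 3-[4-(TBS-oxy)-3-prenylphenyl]-4-hydroxyfuran-2(5H)-one | OC1=C(C(=O)OC1)c2ccc(O[Si](C)(C)C(C)(C)C)c(CC=C(C)C)c2
F3 | step 8 | (3S)-5-bromo-3-[4-(TBS-oxy)-3-prenylphenyl]-3-prenylfuran-2,4(3H,5H)-dione | BrC1OC(=O)[C@@](CC=C(C)C)(c2ccc(O[Si](C)(C)C(C)(C)C)c(CC=C(C)C)c2)C1=O
F4 | step 8 | {(4S)-4-[4-(TBS-oxy)-3-prenylphenyl]-3,5-dioxo-4-prenyloxolan-2-yl}triphenylphosphonium bromide | [Br-].c1ccccc1[P+](c2ccccc2)(c3ccccc3)C4OC(=O)[C@@](CC=C(C)C)(c5ccc(O[Si](C)(C)C(C)(C)C)c(CC=C(C)C)c5)C4=O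
F5 | step 1 | 2-[4-hydroxy-3-(4,4,5,5-tetramethyl-1,3,2-dioxaborolan-2-yl)phenyl]acetic acid | OC(=O)Cc1ccc(O)c(B2OC(C)(C)C(C)(C)O2)c1
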